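All runs are calculated for an exercise, and the scatter is random.

A left-handed product near 50.0% of the substrates charged looks finished, yet the small gap to that ceiling hides how far the flask has gone, so we reckon with the fraction of left-handed substrate left, which is one minus twice the reading.

| setting | winter | noon | midnight | flask |
|---|---|---|---|---|
| left-handed substrate | 0.56 M | 0.88 M | 0.40 M | 0.40 M |
| right-handed substrate | 0.56 M | 0.88 M | 0.40 M | 0.40 M |
| gas | 16 mM (held) | 16 mM (held) | 16 mM (held) | 16 mM (held) |
| catalyst | 2 mol% | 2 mol% | 1 mol% | 2 mol% |
| remark | run made earlier | run made earlier | run made earlier |  |
| time |  |  |  | 2.5 min |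

| run | time / min | left-handed product / % |
|---|---|---|
| winter | 0.200 | 10.3 |
| winter | 0.333 | 15.7 |
| winter | 0.500 | 23.7 |
| winter | 0.667 | 28.7 |
| winter | 1.00 | 37.3 |
| winter | 1.50 | 45.7 |
| winter | 2.50 | 49.7 |
| noon | 0.333 | 14.6 |
| noon | 0.667 | 25.7 |
| noon | 1.00 | 36.1 |
| noon | 1.33 | 43.4 |
| noon | 2.00 | 48.8 |
| noon | 2.50 | 49.3 |
| midnight | 0.200 | 6.2 |
| midnight | 0.417 | 11.6 |
| midnight | 0.667 | 18.3 |
| midnight | 1.33 | 30.8 |
| midnight | 2.50 | 42.5 |

(readings scatter by 0.5 percentage points)

- catalyst is single-handed; left-handed substrate and right-handed substrate are mirror images of each other, charged as a racemate, each of them at the stated concentration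
- at the start none of partner is dissolved
- the earlier runs were read with a standard deviation of 0.5 percentage points
- what may be going on: partner + catalyst + right-handed substrate -> catalyst + right-handed product; gas <-> partner; partner + catalyst + left-handed substrate -> catalyst + left-handed product

- the left-handed product standing at 2.5 min, as a percentage of the left-handed substrate and right-handed substrate together charged
- the change that raises the amount of left-handed product at 2.5 min, in percent of the left-handed substrate and right-handed substrate together charged most ("none" if none brings more than 2 percentage points) (zeta / gamma / delta / none)
- amount of left-handed product at 2.5 min, in percent of the left-handed substrate and right-handed substrate together charged, after delta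

- zeta: doubling the saturation concentration of gas, all else as stated
- gamma: doubling the amount of catalyst, all else as stated
- delta: doubling the transfer coefficient of the gas, all else as stated

The midnight run has the flask's substrate charges and half its catalyst, and its reading at 2.50 min leaves 15.0% of the left-handed substrate. We assume pseudo-first-order decay with partner standing alike in both, and carry the clearance constant, the logarithm of one over the fraction left per catalyst concentration and per time: 3.16 M⁻¹ s⁻¹. With 8.00 mM of catalyst for 2.5 min, the flask keeps 2.25% of its left-handed substrate by our reckoning, so we commit to 48.9% of left-handed product, and to none as the best change, since the gap of 1.1 percentage points to the ceiling is smaller than 2 points.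

The forecast gave 48.7%, none and 49.1% after delta, holding that “Only about 1.3 points remain below the 50% ceiling, so no change can add more than 2 points”.

The flask gives 48.6%, best change none (zeta 1.4 points, gamma 1.3 points, delta 0.46 points), and 49.1% after delta.

    partner + catalyst + right-handed substrate → catalyst + right-handed product (k = 80.0 M⁻² s⁻¹)
    gas ⇌ partner, rate k2*(csat - [partner]) (kL = 1.51 s⁻¹)
    partner + catalyst + left-handed substrate → catalyst + left-handed product (k = 231 M⁻² s⁻¹)

The flask keeps 2.8% of its left-handed substrate at 2.50 min, a clearance constant of 2.99 M⁻¹ s⁻¹, smaller than our 3.16 M⁻¹ s⁻¹. At 0.720 min in the flask, the half-life of partner by the right-handed step is 0.061 min, far shorter than the 1.5 min of right-handed substrate by that step, and partner is made 1.01 times as fast as it is used. For a second flask, like this one but with 0.5 mol% of catalyst, our constant leaves 38.7% of the left-handed substrate against the 37% that second flask keeps, and that second flask holds 31.5% of left-handed product.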